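Charge the missing points of single product to the partner in excess, and reckon them as a small correction on a rate law.

| flask | starting material | partner | remark | time |
|---|---|---|---|---|
| north-west | 0.30 M | 0.58 equiv | run made earlier |  |
| east | 0.30 M | 3.9 equiv | run made earlier |  |
| eta | 0.30 M | 2.50 equiv |  | 25 h |
| delta | 0.30 M | 0.500 equiv |  | 25 h |
| beta | 0.30 M | 2.00 equiv |  | 25 h |

- north-west (time / h: single product / %): 4.00: 18.2; 8.00: 30.5; 10.0: 33.0; 15.0: 41.4; 20.0: 43.9
- east (time / h: single product / %): 1.33: 41.4; 2.50: 59.4; 5.00: 80.0; 10.0: 89.2; 20.0: 89.1

(standard deviation of a reading: 1 percentage point)

- a reading or a percentage of single product counts all its forms, free or not

- which of these holds the largest part of the starting material at the end of eta (starting material / single product / double product)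
- which of these holds the largest part of the starting material at the end of delta (starting material / single product / double product)
- which of these holds the largest part of the starting material at the end of beta (starting material / single product / double product)
- final single product in eta, as a percentage of the starting material charged

Partner and starting material meet one to one, so a second-order law gives its constant k from a single reading. Take it from opposite sides. North-west, where partner is the limiting reagent, gives 0.350 L mol⁻¹ h⁻¹ at 10.0 h; east, with partner in excess, gives 0.338 L mol⁻¹ h⁻¹ at 2.50 h. The two ways agree within the scatter, so I carry their mean, 0.344 L mol⁻¹ h⁻¹. With q the equivalents and x equal to q minus one, the part of the starting material left after time t is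

left = x / (q·exp(k·[starting material]·x·t) − 1)

Now run both flasks to their last reading. In north-west the law gives 44.5% single product and the reading is 43.9%. In east the law leaves 0.186% of the starting material, yet the readings of single product stand at 89.2% and 89.1%. Law and readings part here, and the law is what cheats: it counts starting material gone, which is not the same as single product made. The gap shows in east, with partner in excess, and not in north-west, with partner lacking, so I keep 3.69% of the charge per equivalent beyond one, as read from the last east reading, as the excess toll. Both runs stood at 0.30 M, so how it moves with concentration is unread.

eta: left 1.26%, toll 5.54%, single product 93.2%

beta: left 3.93%, toll 3.69%, single product 92.4%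

delta: partner lacking, no toll: left 58.0%, single product 42.0%

In eta the two corrections are small beside the main term, so the largest holder there is safe while the last points of the percentage are less so.

The forecast names single product, starting material and single product for eta, delta and beta, and 93% for eta, beside my 93.2%, from another reading of the gap: “So I read the missing 11% as double product”.

The flask gives single product, starting material and single product, and 90.6% in eta.

    partner + single product → double product + by-product (k = 0.0197 L mol⁻¹ h⁻¹)
    starting material + by-product → side product (k = 0.0443 L mol⁻¹ h⁻¹)
    starting material + partner → single product + by-product (k = 0.389 L mol⁻¹ h⁻¹)
    crystals ⇌ single product, rate k4*(cs4 - [single product]) while solid is left; crystals form when [single product] > cs4 (solubility = 10.0 mM, k = 3.35 h⁻¹)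
    partner + single product → over-reaction product (k = 0.0846 L mol⁻¹ h⁻¹)

In eta the shortfall, the part that is neither single product nor starting material, is 8.78% against the toll of 5.54%, with 0.617% of starting material left against 1.26%. Now take the neighbour: the eta flask at 0.12 M of starting material, equivalents and time held. Its excess in equivalents is unchanged, so I charge the same toll of 5.54%, though its move with concentration is unread; the law leaves 13.9%, which gives 80.6% single product. That flask holds 10.6% of starting material, has a shortfall of 7.60%, and gives 81.8% of single product.

The runs come from a simulation from invented constants.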